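**Remark on the chemistry:** the target is achiral; chroman 7, carbinol 11 and fallback alcohol F2 are handled as racemates because their stereocentres are removed later in the route.

## Analysis of the target

- The target is an achiral 2-hydroxybenzophenone with a 1,3-diarylpropane arm: three benzene rings joined by a ketone and by a saturated three-carbon chain, with no stereocentre and no ring fusion.
- Ring A is tetrasubstituted. Numbered from the carbon bearing the ketone, it has the aroyl group at C1, a free hydroxyl at C2, a methoxy group at C4 and the chain Ca–Cb–Cc at C5; C3 and C6 carry hydrogen.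
- Ring B is the 4-hydroxyphenyl group on the carbonyl. Ring C is the 4-hydroxyphenyl group on Cc, the far end of the chain.
- The sensitive groups are the three phenols (the C2 hydroxyl is hydrogen-bonded to the ketone), the diaryl ketone, which can be over-reduced, and the electron-rich ring A, which is easily alkylated.
- The difficulty is the 1,2,4,5 pattern of ring A. The two ring-A oxygens must end up different (C2 free, C4 methylated) while two more phenols are present, and the chain and the aroyl group must go to C5 and C1 without ambiguity.
- The strategy rests on one feature: the C4 oxygen is ortho to the chain at C5, and Cc is benzylic to the electron-rich ring C. The array O–C4–C5–Ca–Cb–Cc(ring C) is therefore a 2-arylchroman (flavan) whose O–Cc bond has been reduced away.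
- Reconnecting O to Cc gives a pyran ring that a [4+2] cycloaddition can assemble. Cleaving that bond afterwards frees exactly one phenol, the one that has to be methylated.

## Retrosynthetic reasoning

**13 to 12.** The three phenols are unmasked last by cutting three O–benzyl bonds. One protecting group for all three keeps the end game to a single operation, and benzyl ethers tolerate the heat, acid, base and organolithium used earlier.

**12 to 11, then to 9 and 4.** The bond between C1 of ring A and the carbonyl carbon is cut. Ring A becomes the nucleophile (aryllithium 10, from bromide 9) and ring B arrives as aldehyde 4, followed by oxidation of carbinol 11. The cut is made on the ring-A side because a bromine can mark C1 from the first compound onwards, so the position of the ketone is never decided by electrophilic substitution on a ring with several activated sites. No Lewis acid, which would endanger the benzyl ethers, is needed.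

**9 to 8.** The O–methyl bond is cut. At this stage the C4 oxygen is the only free hydroxyl, so the forward methylation has no competitor.

**8 to 7.** The O–Cc bond is reconnected, turning the open chain phenol into chroman 7. The forward step has to break only this benzylic C–O bond and deliver a hydride to Cc. The 4-benzyloxyphenyl group on Cc makes ionisation there easy, whereas the aryl ether bond on the ring-A side cannot ionise.

**7 to 5 and 6, and 6 to 3.** Two bonds of the pyran ring are cut at once, Ca–Cb and O–Cc. This gives styrene 5 and quinone methide 6, which is formed in the flask by dehydration of salicyl alcohol 3. This disconnection builds the whole three-carbon chain and links it to ring A in one step from two simple aromatic pieces. The forward reaction must place the aryl group at C2 of the chroman and not at C3.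

**3 to 2 to 1, and 5 to 4.** Alcohol 3 comes from aldehyde 2 by reduction, and 2 from commercial 1 by benzylation of the hydroxyl that is not hydrogen-bonded to the aldehyde. Compound 1 already has the bromine, both oxygens and the one-carbon handle (the future Ca) in the right positions. Styrene 5 comes from aldehyde 4 by methylenation, so 4 serves twice, as the source of ring C and of ring B.

## Alternatives that were turned down

**Alternative 1: ring A by folding an open polycarbonyl chain.**
- Disconnection: the C1–C6 bond of ring A, leading back to rac-1,9-bis[4-(benzyloxy)phenyl]-6-(dimethoxymethyl)nonane-1,3,5-trione A2.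
- Forward key step: a silyl triflate ionises the acetal; the enol carbon between the aryl ketone and the neighbouring ketone attacks the oxocarbenium carbon, and the six-membered ring aromatises by loss of the methoxy group, giving [4-(benzyloxy)phenyl]{5-[3-(4-(benzyloxy)phenyl)propyl]-2,4-dihydroxyphenyl}methanone A1.
- For: ring A appears with the aroyl group, both oxygens and the chain in place in one step, without halogen or organometal chemistry. The later methylation of A1 at the C4 hydroxyl is credible because the C2 hydroxyl is chelated, so on oxygen differentiation it is as good as the chosen route.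
- Against: A2 is a mixture of tautomers with several ways to close. The enol oxygen on C2 can attack C6 to give a pyranone, the methylene groups can undergo aldol reactions with the ketones, and the acetal carbon sits beta to a ketone and can eliminate. Building A2 requires repeated C-acylation of polyanions and would take more steps than the whole chosen route.
- Comparison: the chosen route buys the 1,2,4,5 pattern as compound 1, keeps every intermediate a stable arene, and places its one uncertain step early.

**Alternative 2: ring B made by cycloaddition on a ring-A ynone.**
- Disconnection: two C–C bonds of ring B, leading back to 1-{2-(benzyloxy)-5-[3-(4-(benzyloxy)phenyl)propyl]-4-methoxyphenyl}prop-2-yn-1-one A4 and (E)-1-methoxy-3-(trimethylsilyloxy)buta-1,3-diene A5.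
- Forward key step: Diels–Alder addition of A5 to A4, then loss of the methoxy group and of silicon, giving {2-(benzyloxy)-5-[3-(4-(benzyloxy)phenyl)propyl]-4-methoxyphenyl}(4-hydroxyphenyl)methanone A3.
- For: the regiochemistry of such dienes with ynones reliably puts the hydroxyl para to the ketone, and the conditions are mild. Ring B arrives with its hydroxyl free, which saves one benzyl group; on that point it is slightly better.
- Against: the step builds the simplest part of the molecule, a para-hydroxyphenyl ring that can be bought as aldehyde 4. A4 already contains all of ring A and the chain, and would itself be made from bromide 9 by metalation, addition to a protected propynal, oxidation and deprotection. That is longer than adding 9 to 4 directly.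
- Comparison: it solves none of the real problems (ring-A pattern, chain attachment) and adds steps. The chosen route spends its key step on exactly those problems.

**Alternative 3: ring A by benzannulation of an oxygenated diene with an aryl ynone.**
- Disconnection: the C1–C2 and C5–C6 bonds of ring A, leading back to {[7-(4-(benzyloxy)phenyl)-1,3-dimethoxyhepta-1,3-dien-1-yl]oxy}trimethylsilane A7 and 1-[4-(benzyloxy)phenyl]prop-2-yn-1-one A8.
- Forward key step: the chain-bearing terminus of A7 bonds to the terminal alkyne carbon of A8 and the ketene acetal carbon bonds to the acyl-bearing carbon; acidic work-up aromatises the adduct to [4-(benzyloxy)phenyl]{5-[3-(4-(benzyloxy)phenyl)propyl]-2-hydroxy-4-methoxyphenyl}methanone A6.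
- For: this is the most convergent plan. A6 has the full skeleton, the methyl ether at C4 and the free C2 hydroxyl in one step, with no protecting group on ring A, and only hydrogenolysis remains. On convergence and on oxygen differentiation it is stronger than the chosen route.
- Against: A7 is a terminally substituted, moisture-sensitive ketene acetal. Making it needs a keto ester with the aryl chain, enol ether formation and silylation with control of the diene geometry, so several steps. The terminal substituent slows the cycloaddition, and ynones often react with such dienes by conjugate addition first, leaving open-chain adducts or pyranones. A8 is prone to polymerisation.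
- Comparison: the total step count would be similar (about nine). The chosen route offers standard aromatic chemistry on stable intermediates, a substitution pattern fixed by the starting material and not by a sensitive diene, and a two-step bypass if its key step fails.

Key step: step 4

## Route

Step 1
Reactants: 1 5-bromo-2,4-dihydroxybenzaldehyde
Product: 2 4-(benzyloxy)-5-bromo-2-hydroxybenzaldehyde
Conditions: BnBr (1.05 equiv), NaHCO3, MeCN, 60 °C
Reagents that add atoms: benzyl bromide, BrCc1ccccc1
Why: Williamson ether synthesis with a weak base; the 4-hydroxyl is para to the aldehyde and more acidic, while the 2-hydroxyl is held in a hydrogen bond to the carbonyl and stays free.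

Step 2
Reactants: 2 4-(benzyloxy)-5-bromo-2-hydroxybenzaldehyde
Product: 3 5-(benzyloxy)-4-bromo-2-(hydroxymethyl)phenol
Conditions: NaBH4, THF/MeOH, 0 °C; aq NH4Cl
Reagents that add atoms: none
Why: Borohydride reduction of an aryl aldehyde; the aryl bromide and benzyl ether are inert. The acid-labile salicyl alcohol should be taken on without acidic handling.

Step 3
Reactants: 4 4-(benzyloxy)benzaldehyde
Product: 5 1-(benzyloxy)-4-ethenylbenzene
Conditions: Ph3PCH3Br, KOtBu, THF, 0 °C to rt
Reagents that add atoms: methyltriphenylphosphonium bromide, C[P+](c1ccccc1)(c1ccccc1)c1ccccc1.[Br-]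
Why: Wittig methylenation of a non-enolisable aryl aldehyde with the unstabilised ylide; no stereochemical issue for a terminal alkene.

Step 4
Reactants: 3 5-(benzyloxy)-4-bromo-2-(hydroxymethyl)phenol; 5 1-(benzyloxy)-4-ethenylbenzene
Product: 7 rac-7-(benzyloxy)-2-[4-(benzyloxy)phenyl]-6-bromochromane, via o-quinone methide 6 (not isolated)
Conditions: 3 added slowly to 5 (3 equiv), BHT (cat.), 1,2-dichlorobenzene, 160 °C, sealed tube
Reagents that add atoms: none
Why: Heating expels water from salicyl alcohol 3 (the benzylic C–O bond is weakened by the para benzyloxy group and the ortho hydroxyl supplies the proton) to give o-quinone methide 6, an electron-poor 1-oxadiene. Compound 6 adds to the electron-rich alkene of 5 in an inverse-electron-demand hetero-Diels–Alder reaction; the closest known reaction type is the thermal union of o-quinone methides with styrenes to give flavans. The addition is concerted but asynchronous: the bond from the exocyclic methylene (Ca) to the styrene terminus (Cb) forms ahead, positive charge builds on the benzylic carbon (Cc), where the 4-benzyloxyphenyl group stabilises it, and the carbonyl oxygen then closes the O–Cc bond. The pyran ring is thus closed by an intermolecular [4+2] cycloaddition, four atoms from 6 and two from 5, and the return of aromaticity to ring A makes it irreversible. The one new stereocentre, C2 of the chroman, is formed with no controlling element, so 7 is racemic; this does not matter because step 5 turns that carbon into a methylene group. The selectivity that matters is regiochemical (2-aryl, not 3-aryl chroman) and follows from the polarisation of 6 (electrophilic methylene, nucleophilic oxygen) matched with that of 5. Self-condensation of 6 is countered by keeping 3 dilute in an excess of 5, and BHT suppresses radical polymerisation of the styrene.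

Step 5
Reactants: 7 rac-7-(benzyloxy)-2-[4-(benzyloxy)phenyl]-6-bromochromane
Product: 8 5-(benzyloxy)-2-{3-[4-(benzyloxy)phenyl]propyl}-4-bromophenol
Conditions: Et3SiH (3 equiv), CF3CO2H (10 equiv), CH2Cl2, 0 °C
Reagents that add atoms: none
Why: Ionic hydrogenation: protonation of the ring oxygen and ionisation of the benzylic O–C2 bond give a 4-alkoxybenzyl cation that takes hydride from the silane. The aryl–oxygen bond cannot ionise, so only the intended bond breaks, and the racemic stereocentre is erased.

Step 6
Reactants: 8 5-(benzyloxy)-2-{3-[4-(benzyloxy)phenyl]propyl}-4-bromophenol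
Product: 9 1-(benzyloxy)-4-{3-[4-(benzyloxy)phenyl]propyl}-2-bromo-5-methoxybenzene
Conditions: MeI, K2CO3, DMF, rt
Reagents that add atoms: iodomethane, CI
Why: Williamson O-methylation of the only free hydroxyl in the molecule; this fixes the C4 methoxy group of ring A and removes the acidic proton before the organolithium step.

Step 7
Reactants: 9 1-(benzyloxy)-4-{3-[4-(benzyloxy)phenyl]propyl}-2-bromo-5-methoxybenzene; 4 4-(benzyloxy)benzaldehyde
Product: 11 rac-{2-(benzyloxy)-5-{3-[4-(benzyloxy)phenyl]propyl}-4-methoxyphenyl}[4-(benzyloxy)phenyl]methanol, via aryllithium 10 (not isolated)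
Conditions: n-BuLi, THF, −78 °C; then 4, −78 to 0 °C; aq NH4Cl
Reagents that add atoms: n-butyllithium, [Li]CCCC (its lithium sits in intermediate 10 only; no atom of it remains in 11)
Why: Bromine–lithium exchange at low temperature is faster than any deprotonation, and the ortho benzyloxy oxygen stabilises aryllithium 10, which adds to the non-enolisable aldehyde. The new carbinol stereocentre is uncontrolled and is removed by the oxidation in step 8.

Step 8
Reactants: 11 rac-{2-(benzyloxy)-5-{3-[4-(benzyloxy)phenyl]propyl}-4-methoxyphenyl}[4-(benzyloxy)phenyl]methanol
Product: 12 {2-(benzyloxy)-5-{3-[4-(benzyloxy)phenyl]propyl}-4-methoxyphenyl}[4-(benzyloxy)phenyl]methanone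
Conditions: MnO2 (activated, excess), CH2Cl2, rt
Reagents that add atoms: none
Why: Neutral heterogeneous oxidation of a doubly benzylic alcohol to the diaryl ketone; it avoids acid, which would ionise this electron-rich carbinol, and leaves the benzylic methylene groups alone.

Step 9
Reactants: 12 {2-(benzyloxy)-5-{3-[4-(benzyloxy)phenyl]propyl}-4-methoxyphenyl}[4-(benzyloxy)phenyl]methanone
Product: 13 {2-hydroxy-5-[3-(4-hydroxyphenyl)propyl]-4-methoxyphenyl}(4-hydroxyphenyl)methanone
Conditions: H2 (1 atm), 10% Pd/C, EtOAc/MeOH, rt, stopped when the third benzyl group is gone
Reagents that add atoms: none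
Why: Catalytic hydrogenolysis cleaves the three aryl benzyl ethers in one operation. The ketone is conjugated to three oxygen donors, which makes it a poor substrate for reduction under neutral conditions; the methyl ether is inert.

## Compound list

1 | 5-bromo-2,4-dihydroxybenzaldehyde | O=Cc1cc(Br)c(O)cc1O | starting material
2 | 4-(benzyloxy)-5-bromo-2-hydroxybenzaldehyde | O=Cc1cc(Br)c(OCc2ccccc2)cc1O | intermediate
3 | 5-(benzyloxy)-4-bromo-2-(hydroxymethyl)phenol | OCc1cc(Br)c(OCc2ccccc2)cc1O | intermediate
4 | 4-(benzyloxy)benzaldehyde | O=Cc1ccc(OCc2ccccc2)cc1 | starting material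
5 | 1-(benzyloxy)-4-ethenylbenzene | C=Cc1ccc(OCc2ccccc2)cc1 | intermediate
6 | 3-(benzyloxy)-4-bromo-6-methylidenecyclohexa-2,4-dien-1-one (o-quinone methide, not isolated) | C=C1C=C(Br)C(OCc2ccccc2)=CC1=O | intermediate
7 | rac-7-(benzyloxy)-2-[4-(benzyloxy)phenyl]-6-bromochromane (racemate; the 2S enantiomer is drawn) | Brc1cc2c(cc1OCc1ccccc1)O[C@H](c1ccc(OCc3ccccc3)cc1)CC2 | intermediate
8 | 5-(benzyloxy)-2-{3-[4-(benzyloxy)phenyl]propyl}-4-bromophenol | Oc1cc(OCc2ccccc2)c(Br)cc1CCCc1ccc(OCc2ccccc2)cc1 | intermediate
9 | 1-(benzyloxy)-4-{3-[4-(benzyloxy)phenyl]propyl}-2-bromo-5-methoxybenzene | COc1cc(OCc2ccccc2)c(Br)cc1CCCc1ccc(OCc2ccccc2)cc1 | intermediate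
10 | {2-(benzyloxy)-5-{3-[4-(benzyloxy)phenyl]propyl}-4-methoxyphenyl}lithium (not isolated) | [Li]c1cc(CCCc2ccc(OCc3ccccc3)cc2)c(OC)cc1OCc1ccccc1 | intermediate
11 | rac-{2-(benzyloxy)-5-{3-[4-(benzyloxy)phenyl]propyl}-4-methoxyphenyl}[4-(benzyloxy)phenyl]methanol (racemate) | COc1cc(OCc2ccccc2)c(C(O)c2ccc(OCc3ccccc3)cc2)cc1CCCc1ccc(OCc2ccccc2)cc1 | intermediate
12 | {2-(benzyloxy)-5-{3-[4-(benzyloxy)phenyl]propyl}-4-methoxyphenyl}[4-(benzyloxy)phenyl]methanone | COc1cc(OCc2ccccc2)c(C(=O)c2ccc(OCc3ccccc3)cc2)cc1CCCc1ccc(OCc2ccccc2)cc1 | intermediate
13 | {2-hydroxy-5-[3-(4-hydroxyphenyl)propyl]-4-methoxyphenyl}(4-hydroxyphenyl)methanone | COc1cc(O)c(C(=O)c2ccc(O)cc2)cc1CCCc1ccc(O)cc1 | target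

## Step count and risk

Total step count: 9. Longest linear sequence: 8 steps (1, 2, 4, 5, 6, 7, 8, 9 from compound 1); step 3 is a one-step side branch.

**Step 4 (key step).**
- What may go wrong: the quinone methide may condense with itself or with unreacted 3 (attack of a free phenol ring position on the methylene, as in phenol–formaldehyde chemistry). The styrene may polymerise, because dehydration needs a temperature at which both processes compete with the cycloaddition.
- Fallback: a bypass from aldehyde 2 that builds the chain by carbonyl addition and rejoins at 8, so that steps 4 and 5 drop out. 1-(Benzyloxy)-4-(2-bromoethyl)benzene and magnesium in THF give {2-[4-(benzyloxy)phenyl]ethyl}magnesium bromide F1. A little over two equivalents (the first is spent on the phenol) add to 2 at 0 °C to give rac-5-(benzyloxy)-2-{3-[4-(benzyloxy)phenyl]-1-hydroxypropyl}-4-bromophenol F2. Et3SiH and CF3CO2H in CH2Cl2 at 0 °C then remove the benzylic hydroxyl through the cation stabilised by the ortho hydroxyl and para benzyloxy groups, giving 8.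

**Step 5.**
- What may go wrong: the benzylic cation may be captured by an electron-rich arene of a second molecule (Friedel–Crafts alkylation) faster than by the silane. Prolonged acid may also strip benzyl ethers or cause protodebromination at the carbon para to the freed hydroxyl.
- Fallback: an acid-free route from aldehyde 2 to 8. {2-[4-(Benzyloxy)phenyl]ethyl}triphenylphosphonium bromide F3, made from 1-(benzyloxy)-4-(2-bromoethyl)benzene and PPh3, is deprotonated with excess KOtBu in THF. Wittig olefination of 2 gives 5-(benzyloxy)-2-{3-[4-(benzyloxy)phenyl]prop-1-en-1-yl}-4-bromophenol F4 as an E/Z mixture. Diimide (TsNHNH2, NaOAc, THF/H2O, reflux) saturates the alkene without touching the aryl bromide or the benzyl ethers and gives 8; any migration of the double bond along the chain is harmless because every isomer reduces to 8.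

**Step 7.**
- What may go wrong: the aryllithium may be quenched by proton transfer from the benzylic position of the ortho benzyloxy group (with Wittig rearrangement), or butylated by the 1-bromobutane formed in the exchange, before it meets the aldehyde.
- Fallback: a carbonylative Suzuki coupling from bromide 9 straight to ketone 12, which also removes step 8. Conditions: Pd(OAc)2, di(1-adamantyl)-n-butylphosphine, CO (5 bar), 4-(benzyloxy)phenylboronic acid, K2CO3, toluene, 100 °C; the zerovalent palladium formed in the flask inserts into the C–Br bond, CO insertion is favoured for an electron-rich aryl group, and transmetalation with the boronic acid closes the cycle. No new compound lies on this path (F0).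

**Step 9.**
- What may go wrong: the diaryl ketone may be over-reduced to the carbinol and then to the diarylmethane before the hindered benzyl ether ortho to the carbonyl is cleaved.
- Fallback: non-reductive debenzylation of 12 directly to 13 with BCl3 and pentamethylbenzene in CH2Cl2 at −78 °C. The Lewis acid removes the benzyl groups as cations that the scavenger traps. The C4 methyl ether is para to the ketone, cannot be chelated, and should survive at this temperature. No new compound lies on this path (F0).

## Further compounds

F1 | step 4 | {2-[4-(benzyloxy)phenyl]ethyl}magnesium bromide | Br[Mg]CCc1ccc(OCc2ccccc2)cc1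
F2 | step 4 | rac-5-(benzyloxy)-2-{3-[4-(benzyloxy)phenyl]-1-hydroxypropyl}-4-bromophenol (racemate) | OC(CCc1ccc(OCc2ccccc2)cc1)c1cc(Br)c(OCc2ccccc2)cc1O
F3 | step 5 | {2-[4-(benzyloxy)phenyl]ethyl}triphenylphosphonium bromide | [Br-].c1ccc(cc1)[P+](CCc1ccc(OCc2ccccc2)cc1)(c1ccccc1)c1ccccc1
F4 | step 5 | 5-(benzyloxy)-2-{3-[4-(benzyloxy)phenyl]prop-1-en-1-yl}-4-bromophenol (E/Z mixture) | Oc1cc(OCc2ccccc2)c(Br)cc1C=CCc1ccc(OCc2ccccc2)cc1
F0 | step 7 | none | none
F0 | step 9 | none | none
A1 | alternative 1 | [4-(benzyloxy)phenyl]{5-[3-(4-(benzyloxy)phenyl)propyl]-2,4-dihydroxyphenyl}methanone | Oc1cc(O)c(C(=O)c2ccc(OCc3ccccc3)cc2)cc1CCCc1ccc(OCc2ccccc2)cc1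
A2 | alternative 1 | rac-1,9-bis[4-(benzyloxy)phenyl]-6-(dimethoxymethyl)nonane-1,3,5-trione (racemate) | COC(OC)C(CCCc1ccc(OCc2ccccc2)cc1)C(=O)CC(=O)CC(=O)c1ccc(OCc2ccccc2)cc1
A3 | alternative 2 | {2-(benzyloxy)-5-[3-(4-(benzyloxy)phenyl)propyl]-4-methoxyphenyl}(4-hydroxyphenyl)methanone | COc1cc(OCc2ccccc2)c(C(=O)c2ccc(O)cc2)cc1CCCc1ccc(OCc2ccccc2)cc1
A4 | alternative 2 | 1-{2-(benzyloxy)-5-[3-(4-(benzyloxy)phenyl)propyl]-4-methoxyphenyl}prop-2-yn-1-one | C#CC(=O)c1cc(CCCc2ccc(OCc3ccccc3)cc2)c(OC)cc1OCc1ccccc1
A5 | alternative 2 | (E)-1-methoxy-3-(trimethylsilyloxy)buta-1,3-diene | CO/C=C/C(=C)O[Si](C)(C)C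
A6 | alternative 3 | [4-(benzyloxy)phenyl]{5-[3-(4-(benzyloxy)phenyl)propyl]-2-hydroxy-4-methoxyphenyl}methanone | COc1cc(O)c(C(=O)c2ccc(OCc3ccccc3)cc2)cc1CCCc1ccc(OCc2ccccc2)cc1
A7 | alternative 3 | {[7-(4-(benzyloxy)phenyl)-1,3-dimethoxyhepta-1,3-dien-1-yl]oxy}trimethylsilane (double-bond geometry not fixed) | COC(=CC(OC)=CCCCc1ccc(OCc2ccccc2)cc1)O[Si](C)(C)C
A8 | alternative 3 | 1-[4-(benzyloxy)phenyl]prop-2-yn-1-one | C#CC(=O)c1ccc(OCc2ccccc2)cc1
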